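I began from the target, which can form from whatever starting material the protic impurity leaves, and I supposed that one impurity destroys one starting material. The charges then give 50.0%, the ceiling, the share of the charge open to the target in both grey and blue. This stayed a supposition, since the highest reading, 34.9% in the midnight run, lies below it.

| flask | starting material | protic impurity | free catalyst | temperature | remark | time |
|---|---|---|---|---|---|---|
| autumn | 0.062 M | 0.031 M | 3.5 mol% | −35 °C | run made earlier |  |
| midnight | 0.062 M | 0.031 M | 6 mol% | −24 °C | run made earlier |  |
| spring | 0.062 M | 0.031 M | 9.7 mol% | −35 °C | run made earlier |  |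
| grey | 0.062 M | 0.0310 M | 10 mol% |  | at −20 °C until 5.0 h, from then on at −40 °C | 10 h |
| blue | 0.062 M | 0.0310 M | 3 mol% |  | at −20 °C throughout | 20 h |

- autumn (time / h: target / %): 1.33: 2.2; 4.00: 5.2; 6.00: 7.1; 10.0: 9.3; 15.0: 11.2
- midnight (time / h: target / %): 0.667: 6.3; 2.00: 15.4; 3.00: 19.5; 5.00: 26.1; 8.00: 34.9
- spring (time / h: target / %): 3.00: 11.7; 6.00: 19.7; 8.00: 23.2; 12.0: 26.6; 15.0: 27.9

(standard deviation of a reading: 0.5 percentage points)

- the flask that ends with the higher amount of target, in percent of the starting material charged, or "neither" when 2 percentage points or less lies between them (grey / blue / neither)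
- final target, as a percentage of the starting material charged, in grey
- final target, as a percentage of the starting material charged, in blue

So I reckoned with the room, the ceiling minus the target, and treated its decay as pseudo-first-order. In the midnight run the room shrank from 24 percentage points to 15 points between its last two readings:

rate at −24 °C = ln(room before / room after) / time = 0.153 h⁻¹

The first readings of the autumn and midnight runs, taken per catalyst, gave a temperature factor of 1.55 for the step to −20 °C. Scaling by loading as well, I had:

blue: rate 0.119 h⁻¹, target = ceiling × (1 − exp(−rate × time)) = 45.3%

grey, warm stage: rate 0.395 h⁻¹, room left 6.9 points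

grey, cold stage, at the autumn run's opening pace scaled to grey's loading: rate 0.0473 h⁻¹, target 44.5%

The weak link was the temperature factor, since the midnight run's first reading already carries some fading. Doubling both warm rates gave blue 49.6% and grey, before its cold stage, 49.0%. I therefore committed to both flasks lying between my reckoning and the ceiling, with less than the margin between them.

The forecast gave 58% for grey and 57% for blue, above my ceiling, and chose neither: “These are too close to separate, so neither.”

Grey ended at 47.6% and blue at 47.8%, so the answer is neither. At 20.0 h blue held 50.0% quenched substrate and 0% protic impurity. The ceiling less blue's target is 2.2 points, and 2.2% of starting material still stood there.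

    starting material + free catalyst → catalyst intermediate A (k = 7.60 M⁻¹ min⁻¹, Ea = 48.0 kJ mol⁻¹)
    catalyst intermediate A → catalyst intermediate B (k = 0.100 min⁻¹, Ea = 70.0 kJ mol⁻¹)
    catalyst intermediate B → free catalyst + target (k = 2.00 min⁻¹, Ea = 72.0 kJ mol⁻¹)
    starting material + protic impurity → quenched substrate (k = 1.50 M⁻¹ min⁻¹, Ea = 60.0 kJ mol⁻¹)
    free catalyst ⇌ dormant form (K = 3.80, k = 0.200 min⁻¹, Ea = 75.0 kJ mol⁻¹, ΔH = −68.0 kJ mol⁻¹)
    (constants at −20 °C)

For the neighbour of blue with 0.053 M of protic impurity, the same one-for-one reckoning, with that impurity counted as wholly spent, gives an estimate of 14.5%. Its computed target is 14.9%, a little above that estimate, and with 0.68% of the impurity's own charge still there at the end of this neighbour, the share of starting material it leaves is 15.1%.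

(The runs come from a simulation with made-up constants; scatter was added.)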